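Every unit that has ever become monomer in chains stays counted in the sum of monomer in chains and over-reaction product, since the first-order over-reaction turns one into the other unit for unit. The share asked is therefore a fraction left, not a fraction made.

| setting | teal | grey | green | red |
|---|---|---|---|---|
| free monomer | 2.0 mM | 2.0 mM | 2.0 mM (fed, over 32.0 s) | 2.0 mM |
| initiator | 5.7 mol% | 5.7 mol% | 5.7 mol% | 5.7 mol% |
| time | 40 s |  | 40 s |  |
| remark | a closed flask charged with all of it at once and left for 40 s | one stirred flow tank at steady state, fed with the mixture as stated, mean residence time 120 s | a stirred flask in which free monomer is dosed at a steady rate over 32.0 s without added volume, worked up at 40 s | a single well-mixed tank run continuously and read at steady state, 40 s in it on average |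

    monomer in chains → over-reaction product (k1 = 0.0044 s⁻¹)
    free monomer + living end → monomer in chains + living end, rate k2*[living end]*[free monomer] (k2 = 180 M⁻¹ s⁻¹)
    initiator ⇌ dormant form (K3 = 0.48, k3 = 0.039 s⁻¹)
    free monomer + initiator → spent initiator (k4 = 47 M⁻¹ s⁻¹)
    free monomer + initiator → living end + monomer in chains (k5 = 170 M⁻¹ s⁻¹)

- the stated concentrations are those of everything mixed, before any reaction; amounts are the same in each set-up
- the feed brings no volume worth counting
- run time (teal): 40 s

* the set-up with the highest share of monomer in chains in all that became monomer in chains or over-reaction product, at the outlet or at the end ("none" if the first two lie within 2 percentage points) (teal / grey / green / red / none)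
* share of monomer in chains in all that became monomer in chains or over-reaction product, at the outlet or at the end, teal
* share of monomer in chains in all that became monomer in chains or over-reaction product, at the outlet or at the end, grey
* share of monomer in chains in all that became monomer in chains or over-reaction product, at the outlet or at the end, green
* share of monomer in chains in all that became monomer in chains or over-reaction product, at the outlet or at the end, red

Two times compare: how long monomer in chains has sat in the vessel, and its lifetime against over-reaction, the reciprocal of 0.0044 s⁻¹, 227 s. In a steady tank, [over-reaction product] leaves by the outflow as fast as it forms, so [over-reaction product]/[monomer in chains] equals residence time over lifetime, and the rate of making cancels. The fraction left is one over one plus that ratio: by my reckoning 65.4% for grey and 85.0% for red.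

In the closed flasks the half-life of monomer in chains, 160 s, is longer than the 40 s run, so the fraction left stands close to the exponential of minus mean age over lifetime. For teal, taking the making as steady, the mean age is half the run, which gives roughly 91.6%. For green, the making starts from nothing and rises while the dose runs, so I take the mean age as nearer a third of the run, which gives roughly 94.3%. My choice is green, ahead by 2.7 percentage points, more than the margin.

The forecast also names green, with 90.2% for teal, 65.4% for grey, 93% for green and 85% for red: “Green edges teal because dosing delays chain formation”. Its tanks match my reckoning; its closed flasks stand lower than mine.

The simulation gives 90.8% for teal, 65.4% for grey, 94.0% for green and 85.0% for red, so green is best. Read back through the lifetime by that exponential, the age of monomer in chains stands at 14.0 s in green and 21.9 s in teal, both shorter than 227 s. Dosed over 12.0 s, green reads 92.3%, 1.5 points above teal, less than the margin, and the answer to best then turns to none. Green held to 400 s gives 25.4%, which by the same exponential stands for an age of 311 s, longer than the lifetime.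

The numbers are those of an exercise; no experiment stands behind them.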